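Numbering follows the pyrano[3,2-b]pyran core (lactone O1, C2, C3, C4, C4a, ether O5, C6, C7, C8, C8a). Everything rests on the C8–C8a bond of the tetrahydropyran ring (ring A): C7(O)–C8(Me)–C8a(O) is an aldol retron once C7 is a ketone. An acyclic keto aldehyde, whose ethyl ketone (C6–C7–C8) and non-enolisable aldehyde (C8a on quaternary C4a) are joined only through ether O5, is closed by a one-pot silyl triflate enolisation / intramolecular Mukaiyama aldol that forms ring A and sets C8 and C8a, all substituents equatorial. The hindered O5 ether comes from an epoxide opening by ethyl (S)-lactate through a temporary 1,4-dioxanone (ring C).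

Key step: step 7

Remark (ring labels): ring A is the tetrahydropyran (O5, C6, C7, C8, C8a, C4a), ring B the δ-lactone (O1, C2, C3, C4, C4a, C8a), ring C the temporary 1,4-dioxane ring of compounds 8–11.
Remark (assumption): in step 1 the (S)-enantiomer of the phosphoric acid is assigned by analogy with the facial preference of this catalyst class for aryl aldehydes; if methacrolein responded in the opposite sense, the (R)-catalyst would be taken.

Step 1
Reactants: 1 methacrolein; 2 (E)-crotylboronic acid pinacol ester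
Product: 4 (3S,4S)-2,4-dimethylhexa-1,5-dien-3-ol, via pinacol borate ester 3 (not isolated)
Conditions: (S)-TRIP [(S)-3,3'-bis(2,4,6-triisopropylphenyl)-1,1'-binaphthyl-2,2'-diyl hydrogen phosphate] (5 mol %), 4 Å MS, toluene, −30 °C; then H2O
Reagents that add atoms: none
Why: Brønsted-acid-catalysed crotylboration through a closed chair (Zimmerman–Traxler type) transition state: the (E)-crotyl geometry fixes the 3,4-anti relationship and the chiral phosphate, hydrogen-bonded to the boronate oxygen, directs attack to the Si face of the aldehyde, setting C4 and C3 of the core.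

Step 2
Reactants: 4 (3S,4S)-2,4-dimethylhexa-1,5-dien-3-ol
Product: 5 (1S,2S)-2-methyl-1-[(2R)-2-methyloxiran-2-yl]but-3-en-1-ol
Conditions: VO(acac)2 (2 mol %), t-BuOOH (1.3 equiv, decane), CH2Cl2, 0 °C
Reagents that add atoms: tert-butyl hydroperoxide, CC(C)(C)OO
Why: Hydroxyl-directed vanadium-catalysed epoxidation touches only the allylic 1,1-disubstituted alkene, and A(1,2) strain between the alkene methyl and the carbinol substituent in the vanadate ester favours the erythro epoxy alcohol, i.e. the (2R)-oxirane.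

Step 3
Reactants: 5 (1S,2S)-2-methyl-1-[(2R)-2-methyloxiran-2-yl]but-3-en-1-ol; 6 ethyl (S)-lactate
Product: 8 (3S,5S)-5-[(1S,2S)-1-hydroxy-2-methylbut-3-en-1-yl]-3,5-dimethyl-1,4-dioxan-2-one, via hydroxy ester 7 (not isolated)
Conditions: 6 (10 equiv), BF3·OEt2 (0.1 equiv), CH2Cl2, −40 → 0 °C; excess 6 evaporated; then TsOH·H2O (5 mol %), toluene, 60 °C
Reagents that add atoms: none
Why: Lewis-acid-catalysed alcoholysis of a 2,2-disubstituted epoxide takes place at the tertiary carbon by a borderline SN2 path with inversion, which sets C4a with O5 syn to the C4 hydroxyl, the lactate stereocentre (C6) is not touched, and acid-catalysed transesterification by the primary hydroxyl, faster than by the hindered secondary one, then closes ring C.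

Step 4
Reactants: 8 (3S,5S)-5-[(1S,2S)-1-hydroxy-2-methylbut-3-en-1-yl]-3,5-dimethyl-1,4-dioxan-2-one
Product: 9 (3S,5S)-5-[(1S,2S)-1-{[tert-butyl(dimethyl)silyl]oxy}-2-methylbut-3-en-1-yl]-3,5-dimethyl-1,4-dioxan-2-one
Conditions: TBSOTf (1.3 equiv), 2,6-lutidine (2 equiv), CH2Cl2, −78 → 0 °C
Reagents that add atoms: tert-butyldimethylsilyl trifluoromethanesulfonate, CC(C)(C)[Si](C)(C)OS(=O)(=O)C(F)(F)F
Why: Silyl triflate silylation of the hindered secondary hydroxyl; the lactone and the alkene are inert and no stereocentre is affected.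

Step 5
Reactants: 9 (3S,5S)-5-[(1S,2S)-1-{[tert-butyl(dimethyl)silyl]oxy}-2-methylbut-3-en-1-yl]-3,5-dimethyl-1,4-dioxan-2-one
Product: 11 (3S,5S)-5-[(1S,2S)-1-{[tert-butyl(dimethyl)silyl]oxy}-2-methylbut-3-en-1-yl]-2-ethyl-3,5-dimethyl-1,4-dioxan-2-ol (anomeric mixture), via lithium hemiketal alkoxide 10 (not isolated)
Conditions: EtLi (1.1 equiv), THF, −78 °C; then H2O
Reagents that add atoms: ethyllithium, [Li]CC
Why: Addition of an alkyllithium to a δ-lactone stops at the tetrahedral lithium alkoxide at −78 °C, which survives until the aqueous quench and gives the cyclic hemiketal (masked ethyl ketone); the new hemiketal centre is inconsequential.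

Step 6
Reactants: 11 (3S,5S)-5-[(1S,2S)-1-{[tert-butyl(dimethyl)silyl]oxy}-2-methylbut-3-en-1-yl]-2-ethyl-3,5-dimethyl-1,4-dioxan-2-ol
Product: 12 (2R,3S,4S)-3-{[tert-butyl(dimethyl)silyl]oxy}-2,4-dimethyl-2-{[(2S)-3-oxopentan-2-yl]oxy}hex-5-enal
Conditions: Dess–Martin periodinane (1.5 equiv), CH2Cl2, 0 °C → rt; used crude
Reagents that add atoms: none
Why: Dess–Martin oxidation drains the small equilibrium share of the open δ-hydroxy ketone, whose primary alcohol is oxidised to the aldehyde, while the tertiary hemiketal hydroxyl cannot be oxidised and the new aldehyde, on quaternary C4a, cannot enolise.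

Step 7
Reactants: 12 (2R,3S,4S)-3-{[tert-butyl(dimethyl)silyl]oxy}-2,4-dimethyl-2-{[(2S)-3-oxopentan-2-yl]oxy}hex-5-enal
Product: 15 (2S,4S,5S,6S)-6-[(1S,2S)-1-{[tert-butyl(dimethyl)silyl]oxy}-2-methylbut-3-en-1-yl]-5-hydroxy-2,4,6-trimethyloxan-3-one, via enol silane 13 (not isolated), via trimethylsilyl ether 14 (not isolated)
Conditions: i-Pr2NEt (3 equiv), TMSOTf (2.5 equiv), CH2Cl2, −78 → −20 °C; then 1 M HCl, THF, 0 °C
Reagents that add atoms: none
Why: TMSOTf/i-Pr2NEt silylates the ketone oxygen and removes a proton from the less hindered ethyl CH2 to give (Z)-enol silane 13, and excess TMSOTf then activates the non-enolisable aldehyde so that C8 of the enol silane attacks C8a and the silyl group ends on the new oxygen (14), which the acid work-up frees. The closest known reaction type is the one-pot silyl triflate/amine enol silane formation–Mukaiyama aldol addition of ketones to non-enolisable aldehydes, here run intramolecularly. Ring A closes in the 6-(enolendo)-exo-trig mode through a chair in which the C6 methyl and the bulky C4 side chain are equatorial and the C4a methyl is axial. C8 is controlled by the (Z)-enol geometry, whose methyl, cis to the siloxy group, becomes equatorial, and C8a by the open, non-chelated transition state, in which the silylated carbonyl oxygen lies antiperiplanar to the enol C7=C8 bond and anti to the C4a–O5 bond (Cornforth-type dipole minimisation) and so ends equatorial, trans to the C8 methyl. The step needs enolisation towards C8 and not C6, secured by the hindered tertiary-alkoxy methine at C6 and by the fact that only the C8 enol silane can reach the aldehyde through a six-membered transition state, and it needs facial selectivity at C8a, secured by the non-chelating silyl Lewis acid and by the C6 and C4a stereocentres that fix the chair.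

Step 8
Reactants: 15 (2S,4S,5S,6S)-6-[(1S,2S)-1-{[tert-butyl(dimethyl)silyl]oxy}-2-methylbut-3-en-1-yl]-5-hydroxy-2,4,6-trimethyloxan-3-one
Product: 18 (3R,4S,4aS,6S,8S,8aS)-4-{[tert-butyl(dimethyl)silyl]oxy}-2-hydroxy-3,4a,6,8-tetramethylhexahydropyrano[3,2-b]pyran-7-one (lactol; anomeric mixture), via ozonide 16 (not isolated), via hydroxy aldehyde 17 (not isolated)
Conditions: O3, CH2Cl2, −78 °C; then PPh3, −78 °C → rt
Reagents that add atoms: ozone, [O-][O+]=O
Why: Ozonolysis (1,3-dipolar cycloaddition, Criegee rearrangement, reductive work-up) cleaves the only C=C bond, and the C2 aldehyde is trapped at once by the equatorial C8a hydroxyl as the six-membered lactol, closing ring B trans-fused.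

Step 9
Reactants: 18 (3R,4S,4aS,6S,8S,8aS)-4-{[tert-butyl(dimethyl)silyl]oxy}-2-hydroxy-3,4a,6,8-tetramethylhexahydropyrano[3,2-b]pyran-7-one
Product: 19 (3R,4S,4aS,6S,8S,8aS)-4-{[tert-butyl(dimethyl)silyl]oxy}-3,4a,6,8-tetramethylhexahydropyrano[3,2-b]pyran-2,7-dione
Conditions: Pr4N[RuO4] (5 mol %), N-methylmorpholine N-oxide (1.5 equiv), 4 Å MS, CH2Cl2, rt
Reagents that add atoms: none
Why: Ley–Griffith oxidation converts the lactol into the δ-lactone under neutral conditions that leave the ketone, its two α-stereocentres and the silyl ether alone.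

Step 10
Reactants: 19 (3R,4S,4aS,6S,8S,8aS)-4-{[tert-butyl(dimethyl)silyl]oxy}-3,4a,6,8-tetramethylhexahydropyrano[3,2-b]pyran-2,7-dione
Product: 20 (3R,4S,4aS,6S,7R,8R,8aS)-4-{[tert-butyl(dimethyl)silyl]oxy}-7-hydroxy-3,4a,6,8-tetramethyloctahydropyrano[3,2-b]pyran-2-one
Conditions: NaBH4 (1 equiv), CeCl3·7H2O (1 equiv), MeOH, −78 °C
Reagents that add atoms: none
Why: Luche-type reduction: the small hydride attacks C7 along the axial trajectory, which is unhindered because both flanking methyls are equatorial and O5 carries no axial substituent, giving the equatorial (7R) alcohol, while low temperature and CeCl3 suppress β-elimination of the lactone oxygen and lactone reduction.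

Step 11
Reactants: 21 hexan-2-one; 22 glyoxylic acid monohydrate
Product: 24 (2E)-4-oxooct-2-enoic acid, via aldol adduct 23 (not isolated)
Conditions: pyrrolidine (0.2 equiv), AcOH (1 equiv), MeOH, 60 °C
Reagents that add atoms: none
Why: Enamine-mediated aldol condensation at the methyl terminus of the methyl ketone with glyoxylic acid followed by dehydration gives the thermodynamically favoured (E)-4-oxo-2-enoic acid.

Step 12
Reactants: 20 (3R,4S,4aS,6S,7R,8R,8aS)-4-{[tert-butyl(dimethyl)silyl]oxy}-7-hydroxy-3,4a,6,8-tetramethyloctahydropyrano[3,2-b]pyran-2-one; 24 (2E)-4-oxooct-2-enoic acid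
Product: 25 (3R,4S,4aS,6S,7R,8R,8aS)-4-{[tert-butyl(dimethyl)silyl]oxy}-3,4a,6,8-tetramethyl-2-oxooctahydropyrano[3,2-b]pyran-7-yl (2E)-4-oxooct-2-enoate
Conditions: DCC (1.5 equiv), DMAP (0.2 equiv), CH2Cl2, 0 °C → rt
Reagents that add atoms: none
Why: Steglich esterification of the only free hydroxyl (equatorial C7–OH) with the carbodiimide-activated acid; the C4 hydroxyl is masked as its silyl ether, so no site selectivity is needed.

Step 13
Reactants: 25 (3R,4S,4aS,6S,7R,8R,8aS)-4-{[tert-butyl(dimethyl)silyl]oxy}-3,4a,6,8-tetramethyl-2-oxooctahydropyrano[3,2-b]pyran-7-yl (2E)-4-oxooct-2-enoate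
Product: 26 botcinin I, (3R,4S,4aR,6S,7R,8R,8aS)-4-hydroxy-3,4a,6,8-tetramethyl-2-oxooctahydropyrano[3,2-b]pyran-7-yl (2E)-4-oxooct-2-enoate
Conditions: HF·pyridine, pyridine, THF, 0 °C → rt
Reagents that add atoms: none
Why: Fluoride-assisted cleavage of the silyl ether under weakly acidic conditions that spare the ene-dione ester and the lactone, and no stereocentre is touched.

Compound list
1 | methacrolein (2-methylprop-2-enal) | C=C(C)C=O | starting material
2 | (E)-crotylboronic acid pinacol ester (2-[(2E)-but-2-en-1-yl]-4,4,5,5-tetramethyl-1,3,2-dioxaborolane) | C/C=C/CB1OC(C)(C)C(C)(C)O1 | starting material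
3 | 2-{[(3S,4S)-2,4-dimethylhexa-1,5-dien-3-yl]oxy}-4,4,5,5-tetramethyl-1,3,2-dioxaborolane | C=C[C@H](C)[C@H](OB1OC(C)(C)C(C)(C)O1)C(C)=C | intermediate (not isolated)
4 | (3S,4S)-2,4-dimethylhexa-1,5-dien-3-ol | C=C[C@H](C)[C@H](O)C(C)=C | intermediate
5 | (1S,2S)-2-methyl-1-[(2R)-2-methyloxiran-2-yl]but-3-en-1-ol | C=C[C@H](C)[C@H](O)[C@@]1(C)CO1 | intermediate
6 | ethyl (S)-lactate (ethyl (2S)-2-hydroxypropanoate) | C[C@H](O)C(=O)OCC | starting material
7 | ethyl (2S)-2-{[(2S,3S,4S)-1,3-dihydroxy-2,4-dimethylhex-5-en-2-yl]oxy}propanoate | C=C[C@H](C)[C@H](O)[C@](C)(CO)O[C@@H](C)C(=O)OCC | intermediate (not isolated)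
8 | (3S,5S)-5-[(1S,2S)-1-hydroxy-2-methylbut-3-en-1-yl]-3,5-dimethyl-1,4-dioxan-2-one | C=C[C@H](C)[C@H](O)[C@]1(C)COC(=O)[C@H](C)O1 | intermediate
9 | (3S,5S)-5-[(1S,2S)-1-{[tert-butyl(dimethyl)silyl]oxy}-2-methylbut-3-en-1-yl]-3,5-dimethyl-1,4-dioxan-2-one | C=C[C@H](C)[C@H](O[Si](C)(C)C(C)(C)C)[C@]1(C)COC(=O)[C@H](C)O1 | intermediate
10 | lithium alkoxide of hemiketal 11 | C=C[C@H](C)[C@H](O[Si](C)(C)C(C)(C)C)[C@]1(C)COC([O-])(CC)[C@H](C)O1.[Li+] | intermediate (not isolated)
11 | (3S,5S)-5-[(1S,2S)-1-{[tert-butyl(dimethyl)silyl]oxy}-2-methylbut-3-en-1-yl]-2-ethyl-3,5-dimethyl-1,4-dioxan-2-ol (anomeric mixture) | C=C[C@H](C)[C@H](O[Si](C)(C)C(C)(C)C)[C@]1(C)COC(O)(CC)[C@H](C)O1 | intermediate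
12 | (2R,3S,4S)-3-{[tert-butyl(dimethyl)silyl]oxy}-2,4-dimethyl-2-{[(2S)-3-oxopentan-2-yl]oxy}hex-5-enal | C=C[C@H](C)[C@H](O[Si](C)(C)C(C)(C)C)[C@](C)(C=O)O[C@@H](C)C(=O)CC | intermediate
13 | (2R,3S,4S)-3-{[tert-butyl(dimethyl)silyl]oxy}-2,4-dimethyl-2-{[(2S,3Z)-3-[(trimethylsilyl)oxy]pent-3-en-2-yl]oxy}hex-5-enal | C=C[C@H](C)[C@H](O[Si](C)(C)C(C)(C)C)[C@](C)(C=O)O[C@@H](C)/C(O[Si](C)(C)C)=C/C | intermediate (not isolated)
14 | 5-O-trimethylsilyl ether of 15 | C=C[C@H](C)[C@H](O[Si](C)(C)C(C)(C)C)[C@@]1(C)O[C@@H](C)C(=O)[C@@H](C)[C@@H]1O[Si](C)(C)C | intermediate (not isolated)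
15 | (2S,4S,5S,6S)-6-[(1S,2S)-1-{[tert-butyl(dimethyl)silyl]oxy}-2-methylbut-3-en-1-yl]-5-hydroxy-2,4,6-trimethyloxan-3-one | C=C[C@H](C)[C@H](O[Si](C)(C)C(C)(C)C)[C@@]1(C)O[C@@H](C)C(=O)[C@@H](C)[C@@H]1O | intermediate
16 | secondary ozonide (1,2,4-trioxolane) from the vinyl group of 15 | C1OOC(O1)[C@H](C)[C@H](O[Si](C)(C)C(C)(C)C)[C@@]2(C)O[C@@H](C)C(=O)[C@@H](C)[C@@H]2O | intermediate (not isolated)
17 | open hydroxy aldehyde (C2 aldehyde, free C8a hydroxyl) from cleavage of the vinyl group of 15 | O=C[C@H](C)[C@H](O[Si](C)(C)C(C)(C)C)[C@@]1(C)O[C@@H](C)C(=O)[C@@H](C)[C@@H]1O | intermediate (not isolated)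
18 | (3R,4S,4aS,6S,8S,8aS)-4-{[tert-butyl(dimethyl)silyl]oxy}-2-hydroxy-3,4a,6,8-tetramethylhexahydropyrano[3,2-b]pyran-7-one (anomeric mixture) | O=C1[C@@H](C)[C@@H]2OC(O)[C@H](C)[C@H](O[Si](C)(C)C(C)(C)C)[C@@]2(C)O[C@H]1C | intermediate
19 | (3R,4S,4aS,6S,8S,8aS)-4-{[tert-butyl(dimethyl)silyl]oxy}-3,4a,6,8-tetramethylhexahydropyrano[3,2-b]pyran-2,7-dione | O=C1[C@@H](C)[C@@H]2OC(=O)[C@H](C)[C@H](O[Si](C)(C)C(C)(C)C)[C@@]2(C)O[C@H]1C | intermediate
20 | (3R,4S,4aS,6S,7R,8R,8aS)-4-{[tert-butyl(dimethyl)silyl]oxy}-7-hydroxy-3,4a,6,8-tetramethyloctahydropyrano[3,2-b]pyran-2-one | O[C@@H]1[C@@H](C)[C@@H]2OC(=O)[C@H](C)[C@H](O[Si](C)(C)C(C)(C)C)[C@@]2(C)O[C@H]1C | intermediate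
21 | hexan-2-one | CCCCC(C)=O | starting material
22 | glyoxylic acid monohydrate (2,2-dihydroxyacetic acid) | OC(O)C(=O)O | starting material
23 | 2-hydroxy-4-oxooctanoic acid | CCCCC(=O)CC(O)C(=O)O | intermediate (not isolated)
24 | (2E)-4-oxooct-2-enoic acid | CCCCC(=O)/C=C/C(=O)O | intermediate
25 | (3R,4S,4aS,6S,7R,8R,8aS)-4-{[tert-butyl(dimethyl)silyl]oxy}-3,4a,6,8-tetramethyl-2-oxooctahydropyrano[3,2-b]pyran-7-yl (2E)-4-oxooct-2-enoate | CCCCC(=O)/C=C/C(=O)O[C@@H]1[C@@H](C)[C@@H]2OC(=O)[C@H](C)[C@H](O[Si](C)(C)C(C)(C)C)[C@@]2(C)O[C@H]1C | intermediate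
26 | botcinin I, (3R,4S,4aR,6S,7R,8R,8aS)-4-hydroxy-3,4a,6,8-tetramethyl-2-oxooctahydropyrano[3,2-b]pyran-7-yl (2E)-4-oxooct-2-enoate | CCCCC(=O)/C=C/C(=O)O[C@@H]1[C@@H](C)[C@@H]2OC(=O)[C@H](C)[C@H](O)[C@@]2(C)O[C@H]1C | target

Total step count: 13. Longest linear sequence: 12 steps (steps 1–10, 12 and 13; step 11 makes the side-chain acid).

Steps most likely to fail

Step 3. The lactate, a weak and hindered nucleophile, may attack the primary epoxide carbon instead of the tertiary one. The tertiary centre may also ionise fully, so that stereochemical fidelity at C4a is lost or a pinacol-type 1,2-hydride shift from C4 intervenes. The later ring closure may in part engage the secondary hydroxyl. Fallback, setting out from 5 and returning at 8: acid-catalysed hydrolysis (HClO4 cat., THF/H2O, 0 °C), in which water as a small nucleophile in large excess opens the epoxide at the tertiary carbon with inversion, should give (2S,3S,4S)-2,4-dimethylhex-5-ene-1,2,3-triol F1. Its primary hydroxyl is acylated selectively with (R)-2-bromopropanoyl chloride (2,4,6-collidine, CH2Cl2, −78 °C) to give the bromo ester F2. NaH (THF, 0 °C) then closes ring C by intramolecular Williamson displacement of bromide by the tertiary alkoxide, with inversion at C6, to give 8. The ether is thus made at the O5–C6 bond instead of the C4a–O5 bond.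

Step 7. The aldehyde may react through a synclinal or chelated transition state, so that the oxygen at C8a ends axial (poor facial selectivity), or silyl enol ether formation may occur in part towards C6. Fallback, setting out from 12 and returning at 20: the C8a stereocentre is set by hydride reduction of a ketone instead of by the aldol. The cyclisation product with the axial C8a hydroxyl, the C8a epimer of 15, F3, is reduced with Me4NBH(OAc)3 (AcOH/MeCN, −20 °C; Evans–Saksena reduction). Hydride should be delivered to C7 from the face of the axial C8a oxygen and give the diol F4 with the equatorial C7 hydroxyl. The less hindered C7 hydroxyl is silylated (TESCl, imidazole, DMF, −20 °C) to the 7-O-triethylsilyl ether of F4, F5. Dess–Martin oxidation removes the faulty centre as the C8a ketone F6. NaBH4 (MeOH, −20 °C) should attack C8a axially, the equatorial trajectory being blocked by the axial C4a methyl, and give the equatorial alcohol F7. Ozonolysis with PPh3 work-up gives the lactol F8, Ley–Griffith oxidation (Pr4N[RuO4], N-methylmorpholine N-oxide) gives the lactone F9, and selective removal of the triethylsilyl ether (PPTS, MeOH, 0 °C) leads to 20.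

Step 5. Ethyllithium may remove the proton α to the lactone carbonyl (loss of configuration at C6), or the tetrahedral intermediate may collapse early and take up a second equivalent. Fallback, setting out from 9 and returning at 11: Takai–Utimoto ethylidenation (CH3CHBr2, Zn, TiCl4, TMEDA, PbCl2 cat., THF, rt) converts the lactone carbonyl into the (Z)-2-ethylidene-1,4-dioxane F10 under non-basic conditions. Mild hydration of this enol ether (PPTS, THF/H2O, rt) gives hemiketal 11.

Further compounds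
F1 | step 3 | (2S,3S,4S)-2,4-dimethylhex-5-ene-1,2,3-triol | C=C[C@H](C)[C@H](O)[C@](C)(CO)O
F2 | step 3 | (2S,3S,4S)-2,3-dihydroxy-2,4-dimethylhex-5-en-1-yl (2R)-2-bromopropanoate | C=C[C@H](C)[C@H](O)[C@](C)(COC(=O)[C@@H](C)Br)O
F3 | step 7 | (2S,4S,5R,6S)-6-[(1S,2S)-1-{[tert-butyl(dimethyl)silyl]oxy}-2-methylbut-3-en-1-yl]-5-hydroxy-2,4,6-trimethyloxan-3-one (C8a epimer of 15) | C=C[C@H](C)[C@H](O[Si](C)(C)C(C)(C)C)[C@@]1(C)O[C@@H](C)C(=O)[C@@H](C)[C@H]1O
F4 | step 7 | diol from F3 with equatorial C7 hydroxyl and axial C8a hydroxyl | C=C[C@H](C)[C@H](O[Si](C)(C)C(C)(C)C)[C@@]1(C)O[C@@H](C)[C@H](O)[C@@H](C)[C@H]1O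
F5 | step 7 | 7-O-triethylsilyl ether of F4 | C=C[C@H](C)[C@H](O[Si](C)(C)C(C)(C)C)[C@@]1(C)O[C@@H](C)[C@H](O[Si](CC)(CC)CC)[C@@H](C)[C@H]1O
F6 | step 7 | C8a ketone from F5 | C=C[C@H](C)[C@H](O[Si](C)(C)C(C)(C)C)[C@@]1(C)O[C@@H](C)[C@H](O[Si](CC)(CC)CC)[C@@H](C)C1=O
F7 | step 7 | alcohol from F6 with equatorial C8a hydroxyl | C=C[C@H](C)[C@H](O[Si](C)(C)C(C)(C)C)[C@@]1(C)O[C@@H](C)[C@H](O[Si](CC)(CC)CC)[C@@H](C)[C@@H]1O
F8 | step 7 | trans-fused lactol from F7 (7-O-triethylsilyl; anomeric mixture) | CC[Si](CC)(CC)O[C@@H]1[C@@H](C)[C@@H]2OC(O)[C@H](C)[C@H](O[Si](C)(C)C(C)(C)C)[C@@]2(C)O[C@H]1C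
F9 | step 7 | 7-O-triethylsilyl ether of 20 | CC[Si](CC)(CC)O[C@@H]1[C@@H](C)[C@@H]2OC(=O)[C@H](C)[C@H](O[Si](C)(C)C(C)(C)C)[C@@]2(C)O[C@H]1C
F10 | step 5 | (2Z,3S,5S)-5-[(1S,2S)-1-{[tert-butyl(dimethyl)silyl]oxy}-2-methylbut-3-en-1-yl]-2-ethylidene-3,5-dimethyl-1,4-dioxane | C=C[C@H](C)[C@H](O[Si](C)(C)C(C)(C)C)[C@]1(C)CO/C(=C\C)[C@H](C)O1
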